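## The problem

The target is a stilbene trimer in which two trans-2,3-diaryl-2,3-dihydrobenzofurans are joined through ring B. Ring B is the benzo ring of the inner furan (O1' on B6, C3' on B5, free hydroxyl on B4) and, through B1, the C2 aryl group of the outer furan. The outer benzo ring A also carries a C6 hydroxyl and an (E)-4-hydroxystyryl group at C4. Rings A and B are contiguously tetrasubstituted and stand beside four other oxygenated rings of similar reactivity, so no substituent can be added late by electrophilic substitution; every position has to arrive with a building block or by a directed reaction. The four stereocentres form two trans pairs, (2S,3S) and (2'S,3'S), separated by ring B and unable to control each other, so two independent sources of absolute configuration are needed. Within a pair the diarylmethine carbon (C3, C3') is configurationally robust, whereas the O-benzylic carbon (C2, C2') carries an ortho,para-oxygenated aryl group, ionises easily and settles trans to its neighbour when it can equilibrate. Those benzylic C–O bonds are also the weak points (acid opens them, oxidants dehydrogenate the ring to a benzofuran), together with the stilbene (acid, hydrogen, oxidants) and nine phenols that must travel as ethers. The enabling feature is that C2 sits on B1, para to the B4 hydroxyl and four bonds from the ring A oxygen O1. Two-electron oxidation of a free B4 phenol in an open-chain precursor makes C2 the exocyclic carbon of a para-quinone methide that O1 can close onto, so the task reduces to an (S)-1,1,2-triarylethane holding the inner furan, with only the ring A and B4 phenols free.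

## Retrosynthesis

**32 from 31.** The last cut is through eight O–CH3 bonds. Methyl ethers are chosen as the permanent protection because the aryl building blocks 4, 9, 17 and 30 are sold as methyl ethers and because they survive organolithium, palladium, hydrogenation and DDQ chemistry. Benzyl ethers would need a hydrogenolysis that the stilbene does not survive. The forward step asks BBr3 to spare the stilbene and both furans.

**31 from 29 and 30.** The C4–vinyl bond is cut next, so the stilbene is made last, after both hydrogenations, the hydrogenolysis and the oxidation. A Suzuki–Miyaura coupling of aryl triflate 29 with alkenylboronic acid 30 is preferred to a Heck reaction because the (E) geometry comes ready-made in 30. The step must couple a hindered triflate beside a free phenol.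

**29 from 27 (key cut).** The O1–C2 bond is cut. Cutting C2–C3 or C3–C3a instead would require both outer stereocentres to be made at once, and closure by substitution at C2 cannot give clean inversion at an ortho,para-oxygenated benzylic carbon. The chosen cut leaves only C3 in the precursor 27, one ring and one stereocentre simpler, and lets C2 follow C3. The forward reaction must oxidise the B4 phenol and not the ring A phenol; the triflate on ring A is there to help with that.

**27 from 24 (through 26 and 25).** Only protecting groups change. The two ortho oxygens of ring A are marked differently: the MOM ether is removed first and its oxygen becomes the triflate (25, 26); the benzyl ether is removed together with the B4 benzyl ether to give the two free phenols of 27. Which ortho oxygen carries which group is immaterial, because rotation about the C3–C3a bond exchanges them.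

**24 from 23.** The C3–H and C2–H bonds are cut: asymmetric hydrogenation of a triarylethylene. This is the most direct catalytic way to a diarylmethine carrying a CH2Ar group (conjugate additions give a chain one carbon too long). It demands a single alkene isomer, because the face that the catalyst selects depends on the geometry.

**23 from 19, 16 and 9 (through 20 and 22).** The C3–aryl bond is cut at the (Z)-enol triflate 22 and the C2–B1 bond at ketone 20. A Wittig reaction or dehydration on a diaryl ketone would give E/Z mixtures, whereas the enolate of 20 has one geometry, which the triflate and the Suzuki coupling preserve. Ring A enters as acetophenone 19, whose carbonyl carbon is C3 and whose methyl group is C2. This avoids a ring A organometallic, which could not be made regioselectively from a 3,5-dialkoxyanisole with three competing lithiation sites.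

**16 from 13 (through 15).** The aryl triflate is traced to a phenol and this to an aldehyde (Dakin oxidation). The formyl group of 13 differentiated the two ring B oxygens in the starting material, was masked during lithiation and deactivates ring B in the inner oxidation. The price is two steps and the loss of one carbon.

**13 from 10 (through 12 and 11).** The O1'–C2' bond is cut in the same way as O1–C2, here as a hydride abstraction from the 2,4-dimethoxybenzylic methylene of 12. C3' is then set by the same hydrogenation as C3 (10 to 11), so step 6 is an early test of step 16.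

**10 from 3, 5 and 9 (through 8, 6 and 7).** Both aryl–C3' bonds are cut at 1,1-dibromoalkene 5. The hindered ring B arylzinc 7 takes the bromide trans to the aryl group, and boronic acid 9 takes the remaining one. Here the ring B organometallic is regiochemically unambiguous, since only one position of 3 lies between two alkoxy groups.

**Building blocks.** Acetal 3 comes from commercial 1 through 2, dibromoalkene 5 from aldehyde 4, and ketone 19 from 17 through 18. In 1 and in 17 hydrogen bonding to the carbonyl group decides which hydroxyl is alkylated first.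

## Roads not taken

Alternative 1: Ring B would be assembled by a Danheiser benzannulation, cutting B5–B6, B3–B4 and B1–B6. Photochemical Wolff rearrangement of an unsaturated diazoketone carrying the finished outer furan gives a vinylketene; this adds to a siloxyalkyne carrying the C3'/C2' unit, and electrocyclic opening and closure deliver phenol A1.
- Merits: it is the most convergent plan. It builds the crowded ring B with all four substituents placed by the mechanism, and it gives B6–OH free and B4–O silylated, a differentiation that costs several protecting-group steps in the chosen plan.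
- Weak points: both stereo pairs must exist before the annulation, so the outer furan still has to be made by another method. The diazoketone half has a β-aryloxy stereocentre (C2) prone to elimination, and the alkyne half a propargylic diarylmethine (C3') prone to allene formation, both under light and heat. The inner ring would then be closed by substitution at a 2,4-dimethoxybenzylic carbon, which ionises.
- Comparison: A1 wins on convergence and on ring B differentiation. The chosen plan sets against this that ring B is bought with its oxygens already distinguished (1), that each stereo pair is made and checked separately, and that no finished stereocentre meets photolysis or prolonged heating.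

Alternative 2: The inner furan would be cut at C2'–C3' and O1'–C2'. Base releases an ortho-quinone methide on ring B from a benzhydrol; a chiral 2,4-dimethoxybenzyl sulfonium ylide adds at C3' and the phenoxide displaces the sulfide, giving bromide A2.
- Merits: two bonds and both inner stereocentres form in one step from simple pieces, trans selectivity is inherent, and A2 would be reached in roughly half the ten steps that the chosen plan spends on 16. On step count for the inner ring this road is better.
- Weak points: enantiocontrol rests on a stoichiometric chiral sulfide with a semi-stabilised benzyl ylide, much less developed than ester-stabilised ylides. 2,4-Dimethoxybenzyl sulfonium salts lose sulfide easily. The B4 oxygen of A2 is a methyl ether that cannot later be told from the other seven, and the outer ring is not addressed.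
- Comparison: the chosen plan sets against the shorter sequence a catalytic, catalyst-controlled reaction that is used twice (so its first use tests the second) and a B4 oxygen that is distinguishable from the start. If the ylide step gave high enantiomeric purity with a cleavable B4 group, it would be the better entry to the inner fragment.

Alternative 3: The inner furan would be cut at the aryl–oxygen bond O1'–B6 together with the B1–CHO bond. n-BuLi deprotonates a C2' alcohol and exchanges a B1 bromide; loss of LiF gives an aryne, the alkoxide adds at B6, and the B1 aryllithium is trapped with DMF to give aldehyde A3.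
- Merits: the ring is closed without ionising or oxidising a benzylic position, so there is no risk of dehydrogenation to a benzofuran, which step 8 of the chosen plan does carry. The tether fixes the regiochemistry, and the formyl handle, the same one as in 13, is installed in the same flask.
- Weak points: the stereochemical problem is moved to an acyclic triaryl alcohol in which C3' and C2' both have to be set beforehand and cannot be corrected afterwards. The substrate holds a doubly benzylic C3'–H next to the aryne-forming ring under n-BuLi, and the aryne can be intercepted by the base. B4 is again a methyl ether.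
- Comparison: the two roads are of similar length up to the aldehyde, and A3 avoids the over-oxidation risk. The chosen plan needs only one centre per ring from asymmetric catalysis, because C2' follows C3' under equilibrating conditions, and exposes no stereodefined intermediate to an organolithium.

Key step: step 20

Remark: the ligand antipode of the iridium catalyst that gives the (S) centres is to be assigned in step 6. Alkenes 10 and 23 have the same arrangement of groups and should call for the same antipode.

## Route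

Step 1
Reactants: 1 4-(benzyloxy)-2-hydroxybenzaldehyde
Product: 2 4-(benzyloxy)-2-(methoxymethoxy)benzaldehyde
Conditions: NaH, MOMCl, DMF, 0 °C to rt
Reagents that add atoms: chloromethyl methyl ether, COCCl
Why: Williamson etherification of the only free (chelated) phenol. The MOM ether later directs the lithiation of step 4 and can be removed with acid beside the benzyl ether.

Step 2
Reactants: 2 4-(benzyloxy)-2-(methoxymethoxy)benzaldehyde
Product: 3 4-(benzyloxy)-1-(dimethoxymethyl)-2-(methoxymethoxy)benzene
Conditions: HC(OMe)3, PPTS (cat.), MeOH, rt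
Reagents that add atoms: trimethyl orthoformate, COC(OC)OC
Why: Acid-catalysed acetalisation masks the aldehyde against n-BuLi. PPTS at room temperature should leave the aryl MOM ether intact.

Step 3
Reactants: 4 2,4-dimethoxybenzaldehyde
Product: 5 1-(2,2-dibromoethenyl)-2,4-dimethoxybenzene
Conditions: CBr4, PPh3, CH2Cl2, 0 °C
Reagents that add atoms: carbon tetrabromide, BrC(Br)(Br)Br
Why: Ramirez dibromoolefination (first stage of the Corey–Fuchs sequence) of an aromatic aldehyde with the ylide Ph3P=CBr2.

Step 4
Reactants: 3 4-(benzyloxy)-1-(dimethoxymethyl)-2-(methoxymethoxy)benzene, 5 1-(2,2-dibromoethenyl)-2,4-dimethoxybenzene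
Product: 8 1-(benzyloxy)-2-[(Z)-1-bromo-2-(2,4-dimethoxyphenyl)ethenyl]-4-(dimethoxymethyl)-3-(methoxymethoxy)benzene, via aryllithium 6 (not isolated), via arylzinc chloride 7 (not isolated)
Conditions: n-BuLi, THF, 0 °C; ZnCl2, 0 °C to rt; 5, PdCl2(DPEphos) (3 mol%), rt to 45 °C
Reagents that add atoms: none
Why: Directed ortho-metalation at the only position flanked by two alkoxy groups, transmetalation to zinc and Negishi coupling. In a 1,1-dibromoalkene oxidative addition takes the bromide trans to the aryl group, so the hindered arylzinc should enter trans to the 2,4-dimethoxyphenyl group and leave the (Z)-bromoalkene.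

Step 5
Reactants: 8 1-(benzyloxy)-2-[(Z)-1-bromo-2-(2,4-dimethoxyphenyl)ethenyl]-4-(dimethoxymethyl)-3-(methoxymethoxy)benzene, 9 (3,5-dimethoxyphenyl)boronic acid
Product: 10 1-(benzyloxy)-2-[(E)-2-(2,4-dimethoxyphenyl)-1-(3,5-dimethoxyphenyl)ethenyl]-4-(dimethoxymethyl)-3-(methoxymethoxy)benzene
Conditions: Pd(OAc)2 (3 mol%), SPhos, K3PO4, toluene/H2O, 70 °C
Reagents that add atoms: none
Why: Suzuki–Miyaura coupling of an alkenyl bromide with retention of geometry. The 3,5-dimethoxyphenyl group ends cis to the 2,4-dimethoxyphenyl group and the alkene should be a single isomer, as the next step requires.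

Step 6
Reactants: 10 1-(benzyloxy)-2-[(E)-2-(2,4-dimethoxyphenyl)-1-(3,5-dimethoxyphenyl)ethenyl]-4-(dimethoxymethyl)-3-(methoxymethoxy)benzene
Product: 11 1-(benzyloxy)-2-[(1S)-2-(2,4-dimethoxyphenyl)-1-(3,5-dimethoxyphenyl)ethyl]-4-(dimethoxymethyl)-3-(methoxymethoxy)benzene
Conditions: H2 (50 bar), [Ir(cod)(tBu-PHOX)]BArF (2 mol%), CH2Cl2, rt
Reagents that add atoms: none
Why: Iridium N,P-catalysed asymmetric hydrogenation of a geometrically defined triaryl-substituted alkene. The perpendicular 2,6-dioxygenated aryl group and the planar 3,5-dimethoxyphenyl group on C3' are told apart by the catalyst, which delivers H2 to one face and sets C3' as S. Any loss of acetal or MOM under the acidic hydride catalyst is harmless, because step 7 removes both.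

Step 7
Reactants: 11 1-(benzyloxy)-2-[(1S)-2-(2,4-dimethoxyphenyl)-1-(3,5-dimethoxyphenyl)ethyl]-4-(dimethoxymethyl)-3-(methoxymethoxy)benzene
Product: 12 4-(benzyloxy)-3-[(1S)-2-(2,4-dimethoxyphenyl)-1-(3,5-dimethoxyphenyl)ethyl]-2-hydroxybenzaldehyde
Conditions: HCl (3 M aq), THF, 45 °C
Reagents that add atoms: water, O
Why: Acid hydrolysis of the dimethyl acetal and of the aryl MOM ether in one operation. Benzyl and methyl ethers are stable, and the B6 phenol is released next to the regenerated formyl group.

Step 8
Reactants: 12 4-(benzyloxy)-3-[(1S)-2-(2,4-dimethoxyphenyl)-1-(3,5-dimethoxyphenyl)ethyl]-2-hydroxybenzaldehyde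
Product: 13 (2S,3S)-4-(benzyloxy)-2-(2,4-dimethoxyphenyl)-3-(3,5-dimethoxyphenyl)-2,3-dihydro-1-benzofuran-7-carbaldehyde
Conditions: DDQ (1.1 equiv), 1,4-dioxane, rt to 50 °C
Reagents that add atoms: none
Why: DDQ abstracts hydride from the 2,4-dimethoxybenzylic methylene (dehydrogenative cyclisation of the flavan and pterocarpan type) and the ortho phenol captures the cation in a 5-exo closure. Attack anti to the C3' aryl group and reversible ionisation should give the trans (2S,3S) ring. The formyl group keeps ring B and the C3' hydrogen out of the oxidation.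

Step 9
Reactants: 13 (2S,3S)-4-(benzyloxy)-2-(2,4-dimethoxyphenyl)-3-(3,5-dimethoxyphenyl)-2,3-dihydro-1-benzofuran-7-carbaldehyde
Product: 15 (2S,3S)-4-(benzyloxy)-2-(2,4-dimethoxyphenyl)-3-(3,5-dimethoxyphenyl)-2,3-dihydro-1-benzofuran-7-ol, via aryl formate 14 (not isolated)
Conditions: mCPBA, CH2Cl2, 0 °C to rt; then K2CO3 (cat.), MeOH
Reagents that add atoms: 3-chloroperoxybenzoic acid, OOC(=O)c1cccc(Cl)c1
Why: Dakin oxidation (Baeyer–Villiger reaction with aryl migration, favoured by the ortho and para oxygens) followed by methanolysis of the formate turns the formyl place-holder into a phenol.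

Step 10
Reactants: 15 (2S,3S)-4-(benzyloxy)-2-(2,4-dimethoxyphenyl)-3-(3,5-dimethoxyphenyl)-2,3-dihydro-1-benzofuran-7-ol
Product: 16 (2S,3S)-4-(benzyloxy)-2-(2,4-dimethoxyphenyl)-3-(3,5-dimethoxyphenyl)-2,3-dihydro-1-benzofuran-7-yl trifluoromethanesulfonate
Conditions: Tf2O, pyridine, CH2Cl2, 0 °C
Reagents that add atoms: trifluoromethanesulfonic anhydride, O=S(=O)(OS(=O)(=O)C(F)(F)F)C(F)(F)F
Why: O-Sulfonylation of the phenol gives the aryl triflate that serves as electrophile in step 13.

Step 11
Reactants: 17 1-(2,6-dihydroxy-4-methoxyphenyl)ethan-1-one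
Product: 18 1-[2-(benzyloxy)-6-hydroxy-4-methoxyphenyl]ethan-1-one
Conditions: BnBr (1.05 equiv), K2CO3, acetone, reflux
Reagents that add atoms: benzyl bromide, BrCc1ccccc1
Why: Williamson mono-benzylation. The two hydroxyls are equivalent, and after the first alkylation the remaining one is held in a hydrogen bond to the carbonyl group and reacts much more slowly.

Step 12
Reactants: 18 1-[2-(benzyloxy)-6-hydroxy-4-methoxyphenyl]ethan-1-one
Product: 19 1-[2-(benzyloxy)-4-methoxy-6-(methoxymethoxy)phenyl]ethan-1-one
Conditions: NaH, MOMCl, DMF, 0 °C to rt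
Reagents that add atoms: chloromethyl methyl ether, COCCl
Why: Williamson etherification of the chelated phenol through its sodium salt. Benzyl and MOM now mark the two ortho oxygens of ring A for separate release.

Step 13
Reactants: 19 1-[2-(benzyloxy)-4-methoxy-6-(methoxymethoxy)phenyl]ethan-1-one, 16 (2S,3S)-4-(benzyloxy)-2-(2,4-dimethoxyphenyl)-3-(3,5-dimethoxyphenyl)-2,3-dihydro-1-benzofuran-7-yl trifluoromethanesulfonate
Product: 20 1-[2-(benzyloxy)-4-methoxy-6-(methoxymethoxy)phenyl]-2-[(2S,3S)-4-(benzyloxy)-2-(2,4-dimethoxyphenyl)-3-(3,5-dimethoxyphenyl)-2,3-dihydro-1-benzofuran-7-yl]ethan-1-one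
Conditions: Pd2(dba)3 (2.5 mol%), XPhos, NaOtBu, toluene, 70 °C
Reagents that add atoms: none
Why: Palladium-catalysed α-arylation of a methyl ketone enolate with an aryl triflate. The 2,6-disubstituted aryl ketone cannot self-condense, and the ortho-substituted aryl group disfavours a second arylation.

Step 14
Reactants: 20 1-[2-(benzyloxy)-4-methoxy-6-(methoxymethoxy)phenyl]-2-[(2S,3S)-4-(benzyloxy)-2-(2,4-dimethoxyphenyl)-3-(3,5-dimethoxyphenyl)-2,3-dihydro-1-benzofuran-7-yl]ethan-1-one
Product: 22 (Z)-1-[2-(benzyloxy)-4-methoxy-6-(methoxymethoxy)phenyl]-2-[(2S,3S)-4-(benzyloxy)-2-(2,4-dimethoxyphenyl)-3-(3,5-dimethoxyphenyl)-2,3-dihydro-1-benzofuran-7-yl]ethenyl trifluoromethanesulfonate, via potassium enolate 21 (not isolated)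
Conditions: KN(SiMe3)2, THF, −78 °C; PhNTf2, −78 to 0 °C
Reagents that add atoms: N-phenylbis(trifluoromethanesulfonimide), O=S(=O)(N(c1ccccc1)S(=O)(=O)C(F)(F)F)C(F)(F)F
Why: Deprotonation of the deoxybenzoin should give the (Z)-enolate, in which the benzofuranyl group avoids the 2,6-disubstituted aryl group. O-Sulfonylation fixes this geometry as the enol triflate.

Step 15
Reactants: 22 (Z)-1-[2-(benzyloxy)-4-methoxy-6-(methoxymethoxy)phenyl]-2-[(2S,3S)-4-(benzyloxy)-2-(2,4-dimethoxyphenyl)-3-(3,5-dimethoxyphenyl)-2,3-dihydro-1-benzofuran-7-yl]ethenyl trifluoromethanesulfonate, 9 (3,5-dimethoxyphenyl)boronic acid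
Product: 23 (2S,3S)-4-(benzyloxy)-7-{(E)-2-[2-(benzyloxy)-4-methoxy-6-(methoxymethoxy)phenyl]-2-(3,5-dimethoxyphenyl)ethenyl}-2-(2,4-dimethoxyphenyl)-3-(3,5-dimethoxyphenyl)-2,3-dihydro-1-benzofuran
Conditions: Pd(PPh3)4 (5 mol%), K3PO4, 1,4-dioxane/H2O, 80 °C
Reagents that add atoms: none
Why: Suzuki–Miyaura coupling of the enol triflate with retention of configuration should give the triarylethylene as a single (E) isomer with ring A trans to ring B.

Step 16
Reactants: 23 (2S,3S)-4-(benzyloxy)-7-{(E)-2-[2-(benzyloxy)-4-methoxy-6-(methoxymethoxy)phenyl]-2-(3,5-dimethoxyphenyl)ethenyl}-2-(2,4-dimethoxyphenyl)-3-(3,5-dimethoxyphenyl)-2,3-dihydro-1-benzofuran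
Product: 24 (2S,3S)-4-(benzyloxy)-7-{(2S)-2-[2-(benzyloxy)-4-methoxy-6-(methoxymethoxy)phenyl]-2-(3,5-dimethoxyphenyl)ethyl}-2-(2,4-dimethoxyphenyl)-3-(3,5-dimethoxyphenyl)-2,3-dihydro-1-benzofuran
Conditions: H2 (50 bar), [Ir(cod)(tBu-PHOX)]BArF (2 mol%), CH2Cl2, rt
Reagents that add atoms: none
Why: The same iridium-catalysed asymmetric hydrogenation as in step 6, on an alkene with the same arrangement of groups (2,6-dioxygenated aryl trans to the third aryl group). The same catalyst antipode should therefore set C3 as S; the inner stereocentres are remote, so the catalyst decides.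

Step 17
Reactants: 24 (2S,3S)-4-(benzyloxy)-7-{(2S)-2-[2-(benzyloxy)-4-methoxy-6-(methoxymethoxy)phenyl]-2-(3,5-dimethoxyphenyl)ethyl}-2-(2,4-dimethoxyphenyl)-3-(3,5-dimethoxyphenyl)-2,3-dihydro-1-benzofuran
Product: 25 3-(benzyloxy)-2-{(1S)-2-[(2S,3S)-4-(benzyloxy)-2-(2,4-dimethoxyphenyl)-3-(3,5-dimethoxyphenyl)-2,3-dihydro-1-benzofuran-7-yl]-1-(3,5-dimethoxyphenyl)ethyl}-5-methoxyphenol
Conditions: HCl (cat.), MeOH/THF, 45 °C
Reagents that add atoms: none
Why: Acid-catalysed transacetalisation removes the MOM group and frees the ring A oxygen that will carry the triflate. Benzyl ethers are stable, and any ionisation of the inner benzylic ether is reversible and returns the trans ring.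

Step 18
Reactants: 25 3-(benzyloxy)-2-{(1S)-2-[(2S,3S)-4-(benzyloxy)-2-(2,4-dimethoxyphenyl)-3-(3,5-dimethoxyphenyl)-2,3-dihydro-1-benzofuran-7-yl]-1-(3,5-dimethoxyphenyl)ethyl}-5-methoxyphenol
Product: 26 3-(benzyloxy)-2-{(1S)-2-[(2S,3S)-4-(benzyloxy)-2-(2,4-dimethoxyphenyl)-3-(3,5-dimethoxyphenyl)-2,3-dihydro-1-benzofuran-7-yl]-1-(3,5-dimethoxyphenyl)ethyl}-5-methoxyphenyl trifluoromethanesulfonate
Conditions: Tf2O, pyridine, CH2Cl2, 0 °C
Reagents that add atoms: trifluoromethanesulfonic anhydride, O=S(=O)(OS(=O)(=O)C(F)(F)F)C(F)(F)F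
Why: O-Sulfonylation of the single free phenol installs the aryl triflate, which is the electron-withdrawing group on ring A in step 20 and the leaving group in step 21.

Step 19
Reactants: 26 3-(benzyloxy)-2-{(1S)-2-[(2S,3S)-4-(benzyloxy)-2-(2,4-dimethoxyphenyl)-3-(3,5-dimethoxyphenyl)-2,3-dihydro-1-benzofuran-7-yl]-1-(3,5-dimethoxyphenyl)ethyl}-5-methoxyphenyl trifluoromethanesulfonate
Product: 27 2-{(1S)-1-(3,5-dimethoxyphenyl)-2-[(2S,3S)-2-(2,4-dimethoxyphenyl)-3-(3,5-dimethoxyphenyl)-4-hydroxy-2,3-dihydro-1-benzofuran-7-yl]ethyl}-3-hydroxy-5-methoxyphenyl trifluoromethanesulfonate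
Conditions: H2 (1 atm), palladium on carbon (Pd/C, 10%), EtOAc, rt
Reagents that add atoms: none
Why: Hydrogenolysis of the two benzyl ethers under neutral conditions frees the ring A phenol and the B4 phenol together. Aryl triflates and methyl ethers are not reduced in the absence of base.

Step 20
Reactants: 27 2-{(1S)-1-(3,5-dimethoxyphenyl)-2-[(2S,3S)-2-(2,4-dimethoxyphenyl)-3-(3,5-dimethoxyphenyl)-4-hydroxy-2,3-dihydro-1-benzofuran-7-yl]ethyl}-3-hydroxy-5-methoxyphenyl trifluoromethanesulfonate
Product: 29 (2S,3S)-2-[(2S,3S)-2-(2,4-dimethoxyphenyl)-3-(3,5-dimethoxyphenyl)-4-hydroxy-2,3-dihydro-1-benzofuran-7-yl]-3-(3,5-dimethoxyphenyl)-6-methoxy-2,3-dihydro-1-benzofuran-4-yl trifluoromethanesulfonate, via para-quinone methide 28 (not isolated)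
Conditions: DDQ (1.05 equiv), CH2Cl2, −20 to 0 °C
Reagents that add atoms: none
Why: DDQ should engage the more electron-rich phenol, that of ring B (two alkyl groups and the O1' ether), and remove hydride from the para-benzylic C2 methylene, giving para-quinone methide 28 with C2 as exocyclic carbon. The ring A phenol then adds to C2 in a conjugate addition and ring B rearomatises, so the O1–C2 bond forms in a 5-exo-trig closure. The closest known reaction type is the oxidative cyclisation of ortho-(2-arylethyl)phenols through quinone methides with DDQ or Ag2O, as in pterocarpan synthesis and in the second stage of dihydrobenzofuran neolignan coupling. C2 should form trans to the C3 aryl group: the phenol attacks the face of the methide away from the 3,5-dimethoxyphenyl group, and the addition is reversible through the quinone methide, so the more stable (2S,3S) ring accumulates. The step needs the oxidant to take the B4 phenol and not to form an ortho-quinone methide at C3 from the ring A phenol; in 27 the C3–H bond is held near the plane of ring A by the two ortho substituents and is poorly aligned for hydride loss, and the triflate makes ring A the less electron-rich phenol. All other oxygens are methyl ethers, which react with DDQ far more slowly than a phenol at −20 to 0 °C, and this also protects the 2,4-dimethoxybenzylic C2'–H of the inner ring. A two-electron oxidant in near-stoichiometric amount is chosen so that the free ortho position B3 is not exposed to phenoxyl radical coupling and the product, itself a para-hydroxybenzyl ether, is not dehydrogenated further.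

Step 21
Reactants: 29 (2S,3S)-2-[(2S,3S)-2-(2,4-dimethoxyphenyl)-3-(3,5-dimethoxyphenyl)-4-hydroxy-2,3-dihydro-1-benzofuran-7-yl]-3-(3,5-dimethoxyphenyl)-6-methoxy-2,3-dihydro-1-benzofuran-4-yl trifluoromethanesulfonate, 30 [(E)-2-(4-methoxyphenyl)ethenyl]boronic acid
Product: 31 (2S,3S)-2-(2,4-dimethoxyphenyl)-3-(3,5-dimethoxyphenyl)-7-{(2S,3S)-3-(3,5-dimethoxyphenyl)-6-methoxy-4-[(E)-2-(4-methoxyphenyl)ethenyl]-2,3-dihydro-1-benzofuran-2-yl}-2,3-dihydro-1-benzofuran-4-ol
Conditions: Pd(OAc)2 (5 mol%), SPhos, K3PO4, THF/H2O, 60 °C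
Reagents that add atoms: none
Why: Suzuki–Miyaura coupling of the hindered aryl triflate with an (E)-alkenylboronic acid transfers the styryl group with retention of the double-bond geometry. The free phenol is tolerated as its phenoxide.

Step 22
Reactants: 31 (2S,3S)-2-(2,4-dimethoxyphenyl)-3-(3,5-dimethoxyphenyl)-7-{(2S,3S)-3-(3,5-dimethoxyphenyl)-6-methoxy-4-[(E)-2-(4-methoxyphenyl)ethenyl]-2,3-dihydro-1-benzofuran-2-yl}-2,3-dihydro-1-benzofuran-4-ol
Product: 32 (2S,3S)-2-[(2S,3S)-2-(2,4-dihydroxyphenyl)-3-(3,5-dihydroxyphenyl)-4-hydroxy-2,3-dihydro-1-benzofuran-7-yl]-3-(3,5-dihydroxyphenyl)-4-[(E)-2-(4-hydroxyphenyl)ethenyl]-2,3-dihydro-1-benzofuran-6-ol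
Conditions: BBr3 (excess), CH2Cl2, −78 to 0 °C; then H2O
Reagents that add atoms: none
Why: Lewis acid cleavage of the eight aryl methyl ethers with BBr3 at low temperature. Both furans are already the more stable trans isomers, so reversible opening at C2 or C2' should return the same configuration, and C3 and C3' are not touched.

## Compound list

1 | 4-(benzyloxy)-2-hydroxybenzaldehyde | O=Cc1ccc(OCc2ccccc2)cc1O | starting material
2 | 4-(benzyloxy)-2-(methoxymethoxy)benzaldehyde | O=Cc1ccc(OCc2ccccc2)cc1OCOC | intermediate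
3 | 4-(benzyloxy)-1-(dimethoxymethyl)-2-(methoxymethoxy)benzene | COC(OC)c1ccc(OCc2ccccc2)cc1OCOC | intermediate
4 | 2,4-dimethoxybenzaldehyde | COc1ccc(C=O)c(OC)c1 | starting material
5 | 1-(2,2-dibromoethenyl)-2,4-dimethoxybenzene | COc1ccc(C=C(Br)Br)c(OC)c1 | intermediate
6 | [6-(benzyloxy)-3-(dimethoxymethyl)-2-(methoxymethoxy)phenyl]lithium (formed in the flask) | [Li]c1c(OCOC)c(C(OC)OC)ccc1OCc1ccccc1 | intermediate
7 | [6-(benzyloxy)-3-(dimethoxymethyl)-2-(methoxymethoxy)phenyl]zinc chloride (formed in the flask) | Cl[Zn]c1c(OCOC)c(C(OC)OC)ccc1OCc1ccccc1 | intermediate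
8 | 1-(benzyloxy)-2-[(Z)-1-bromo-2-(2,4-dimethoxyphenyl)ethenyl]-4-(dimethoxymethyl)-3-(methoxymethoxy)benzene | COc1ccc(/C=C(\Br)c2c(OCOC)c(C(OC)OC)ccc2OCc2ccccc2)c(OC)c1 | intermediate
9 | (3,5-dimethoxyphenyl)boronic acid | COc1cc(OC)cc(B(O)O)c1 | starting material
10 | 1-(benzyloxy)-2-[(E)-2-(2,4-dimethoxyphenyl)-1-(3,5-dimethoxyphenyl)ethenyl]-4-(dimethoxymethyl)-3-(methoxymethoxy)benzene | COc1ccc(/C=C(\c2cc(OC)cc(OC)c2)c2c(OCOC)c(C(OC)OC)ccc2OCc2ccccc2)c(OC)c1 | intermediate
11 | 1-(benzyloxy)-2-[(1S)-2-(2,4-dimethoxyphenyl)-1-(3,5-dimethoxyphenyl)ethyl]-4-(dimethoxymethyl)-3-(methoxymethoxy)benzene | COc1ccc(C[C@@H](c2cc(OC)cc(OC)c2)c2c(OCOC)c(C(OC)OC)ccc2OCc2ccccc2)c(OC)c1 | intermediate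
12 | 4-(benzyloxy)-3-[(1S)-2-(2,4-dimethoxyphenyl)-1-(3,5-dimethoxyphenyl)ethyl]-2-hydroxybenzaldehyde | COc1ccc(C[C@@H](c2cc(OC)cc(OC)c2)c2c(O)c(C=O)ccc2OCc2ccccc2)c(OC)c1 | intermediate
13 | (2S,3S)-4-(benzyloxy)-2-(2,4-dimethoxyphenyl)-3-(3,5-dimethoxyphenyl)-2,3-dihydro-1-benzofuran-7-carbaldehyde | O=Cc1ccc(OCc2ccccc2)c2c1O[C@H](c1ccc(OC)cc1OC)[C@H]2c1cc(OC)cc(OC)c1 | intermediate
14 | (2S,3S)-4-(benzyloxy)-2-(2,4-dimethoxyphenyl)-3-(3,5-dimethoxyphenyl)-2,3-dihydro-1-benzofuran-7-yl formate (formed in the flask) | O=COc1ccc(OCc2ccccc2)c2c1O[C@H](c1ccc(OC)cc1OC)[C@H]2c1cc(OC)cc(OC)c1 | intermediate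
15 | (2S,3S)-4-(benzyloxy)-2-(2,4-dimethoxyphenyl)-3-(3,5-dimethoxyphenyl)-2,3-dihydro-1-benzofuran-7-ol | Oc1ccc(OCc2ccccc2)c2c1O[C@H](c1ccc(OC)cc1OC)[C@H]2c1cc(OC)cc(OC)c1 | intermediate
16 | (2S,3S)-4-(benzyloxy)-2-(2,4-dimethoxyphenyl)-3-(3,5-dimethoxyphenyl)-2,3-dihydro-1-benzofuran-7-yl trifluoromethanesulfonate | O=S(=O)(Oc1ccc(OCc2ccccc2)c2c1O[C@H](c1ccc(OC)cc1OC)[C@H]2c1cc(OC)cc(OC)c1)C(F)(F)F | intermediate
17 | 1-(2,6-dihydroxy-4-methoxyphenyl)ethan-1-one | CC(=O)c1c(O)cc(OC)cc1O | starting material
18 | 1-[2-(benzyloxy)-6-hydroxy-4-methoxyphenyl]ethan-1-one | CC(=O)c1c(O)cc(OC)cc1OCc1ccccc1 | intermediate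
19 | 1-[2-(benzyloxy)-4-methoxy-6-(methoxymethoxy)phenyl]ethan-1-one | CC(=O)c1c(OCOC)cc(OC)cc1OCc1ccccc1 | intermediate
20 | 1-[2-(benzyloxy)-4-methoxy-6-(methoxymethoxy)phenyl]-2-[(2S,3S)-4-(benzyloxy)-2-(2,4-dimethoxyphenyl)-3-(3,5-dimethoxyphenyl)-2,3-dihydro-1-benzofuran-7-yl]ethan-1-one | O=C(Cc1ccc(OCc2ccccc2)c2c1O[C@H](c1ccc(OC)cc1OC)[C@H]2c1cc(OC)cc(OC)c1)c1c(OCOC)cc(OC)cc1OCc1ccccc1 | intermediate
21 | potassium (Z)-enolate of 20, oxygen cis to the benzofuranyl group (formed in the flask) | [K+].[O-]/C(=C\c1ccc(OCc2ccccc2)c2c1O[C@H](c1ccc(OC)cc1OC)[C@H]2c1cc(OC)cc(OC)c1)c1c(OCOC)cc(OC)cc1OCc1ccccc1 | intermediate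
22 | (Z)-1-[2-(benzyloxy)-4-methoxy-6-(methoxymethoxy)phenyl]-2-[(2S,3S)-4-(benzyloxy)-2-(2,4-dimethoxyphenyl)-3-(3,5-dimethoxyphenyl)-2,3-dihydro-1-benzofuran-7-yl]ethenyl trifluoromethanesulfonate | O=S(=O)(O/C(=C\c1ccc(OCc2ccccc2)c2c1O[C@H](c1ccc(OC)cc1OC)[C@H]2c1cc(OC)cc(OC)c1)c1c(OCOC)cc(OC)cc1OCc1ccccc1)C(F)(F)F | intermediate
23 | (2S,3S)-4-(benzyloxy)-7-{(E)-2-[2-(benzyloxy)-4-methoxy-6-(methoxymethoxy)phenyl]-2-(3,5-dimethoxyphenyl)ethenyl}-2-(2,4-dimethoxyphenyl)-3-(3,5-dimethoxyphenyl)-2,3-dihydro-1-benzofuran | COc1cc(OC)cc(c1)/C(=C\c1ccc(OCc2ccccc2)c2c1O[C@H](c1ccc(OC)cc1OC)[C@H]2c1cc(OC)cc(OC)c1)c1c(OCOC)cc(OC)cc1OCc1ccccc1 | intermediate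
24 | (2S,3S)-4-(benzyloxy)-7-{(2S)-2-[2-(benzyloxy)-4-methoxy-6-(methoxymethoxy)phenyl]-2-(3,5-dimethoxyphenyl)ethyl}-2-(2,4-dimethoxyphenyl)-3-(3,5-dimethoxyphenyl)-2,3-dihydro-1-benzofuran | COCOc1cc(OC)cc(OCc2ccccc2)c1[C@@H](Cc1ccc(OCc2ccccc2)c2c1O[C@H](c1ccc(OC)cc1OC)[C@H]2c1cc(OC)cc(OC)c1)c1cc(OC)cc(OC)c1 | intermediate
25 | 3-(benzyloxy)-2-{(1S)-2-[(2S,3S)-4-(benzyloxy)-2-(2,4-dimethoxyphenyl)-3-(3,5-dimethoxyphenyl)-2,3-dihydro-1-benzofuran-7-yl]-1-(3,5-dimethoxyphenyl)ethyl}-5-methoxyphenol | Oc1cc(OC)cc(OCc2ccccc2)c1[C@@H](Cc1ccc(OCc2ccccc2)c2c1O[C@H](c1ccc(OC)cc1OC)[C@H]2c1cc(OC)cc(OC)c1)c1cc(OC)cc(OC)c1 | intermediate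
26 | 3-(benzyloxy)-2-{(1S)-2-[(2S,3S)-4-(benzyloxy)-2-(2,4-dimethoxyphenyl)-3-(3,5-dimethoxyphenyl)-2,3-dihydro-1-benzofuran-7-yl]-1-(3,5-dimethoxyphenyl)ethyl}-5-methoxyphenyl trifluoromethanesulfonate | O=S(=O)(Oc1cc(OC)cc(OCc2ccccc2)c1[C@@H](Cc1ccc(OCc2ccccc2)c2c1O[C@H](c1ccc(OC)cc1OC)[C@H]2c1cc(OC)cc(OC)c1)c1cc(OC)cc(OC)c1)C(F)(F)F | intermediate
27 | 2-{(1S)-1-(3,5-dimethoxyphenyl)-2-[(2S,3S)-2-(2,4-dimethoxyphenyl)-3-(3,5-dimethoxyphenyl)-4-hydroxy-2,3-dihydro-1-benzofuran-7-yl]ethyl}-3-hydroxy-5-methoxyphenyl trifluoromethanesulfonate | O=S(=O)(Oc1cc(OC)cc(O)c1[C@@H](Cc1ccc(O)c2c1O[C@H](c1ccc(OC)cc1OC)[C@H]2c1cc(OC)cc(OC)c1)c1cc(OC)cc(OC)c1)C(F)(F)F | intermediate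
28 | para-quinone methide of ring B: (2S,3S)-2-(2,4-dimethoxyphenyl)-3-(3,5-dimethoxyphenyl)-7-[(2S)-2-aryl-2-(3,5-dimethoxyphenyl)ethylidene]-2,3-dihydro-1-benzofuran-4(7H)-one, aryl = 2-hydroxy-4-methoxy-6-(trifluoromethanesulfonyloxy)phenyl (formed in the flask) | O=S(=O)(Oc1cc(OC)cc(O)c1[C@@H](C=C1C=CC(=O)C2=C1O[C@H](c1ccc(OC)cc1OC)[C@H]2c1cc(OC)cc(OC)c1)c1cc(OC)cc(OC)c1)C(F)(F)F | intermediate
29 | (2S,3S)-2-[(2S,3S)-2-(2,4-dimethoxyphenyl)-3-(3,5-dimethoxyphenyl)-4-hydroxy-2,3-dihydro-1-benzofuran-7-yl]-3-(3,5-dimethoxyphenyl)-6-methoxy-2,3-dihydro-1-benzofuran-4-yl trifluoromethanesulfonate | O=S(=O)(Oc1cc(OC)cc2c1[C@H](c1cc(OC)cc(OC)c1)[C@@H](c1ccc(O)c3c1O[C@H](c1ccc(OC)cc1OC)[C@H]3c1cc(OC)cc(OC)c1)O2)C(F)(F)F | intermediate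
30 | [(E)-2-(4-methoxyphenyl)ethenyl]boronic acid | COc1ccc(/C=C/B(O)O)cc1 | starting material
31 | (2S,3S)-2-(2,4-dimethoxyphenyl)-3-(3,5-dimethoxyphenyl)-7-{(2S,3S)-3-(3,5-dimethoxyphenyl)-6-methoxy-4-[(E)-2-(4-methoxyphenyl)ethenyl]-2,3-dihydro-1-benzofuran-2-yl}-2,3-dihydro-1-benzofuran-4-ol | COc1ccc(/C=C/c2cc(OC)cc3c2[C@H](c2cc(OC)cc(OC)c2)[C@@H](c2ccc(O)c4c2O[C@H](c2ccc(OC)cc2OC)[C@H]4c2cc(OC)cc(OC)c2)O3)cc1 | intermediate
32 | (2S,3S)-2-[(2S,3S)-2-(2,4-dihydroxyphenyl)-3-(3,5-dihydroxyphenyl)-4-hydroxy-2,3-dihydro-1-benzofuran-7-yl]-3-(3,5-dihydroxyphenyl)-4-[(E)-2-(4-hydroxyphenyl)ethenyl]-2,3-dihydro-1-benzofuran-6-ol | Oc1ccc(/C=C/c2cc(O)cc3c2[C@H](c2cc(O)cc(O)c2)[C@@H](c2ccc(O)c4c2O[C@H](c2ccc(O)cc2O)[C@H]4c2cc(O)cc(O)c2)O3)cc1 | target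

## Step count and least certain steps

Total: 22 steps. Longest linear sequence: 19 steps (1, 2, 4 to 10, 13 to 22); steps 3, 11 and 12 prepare the side pieces 5 and 19.

**Step 20 (key step).** The most likely failure is over-oxidation. Product 29 is itself a para-hydroxybenzyl aryl ether, so a second hydride loss at C2 followed by loss of the C3 proton would aromatise the new ring to a benzofuran. Slow hydride abstraction at the inner 2,4-dimethoxybenzylic C2'–H and intermolecular trapping of the quinone methide could add to it. The fallback separates oxidation from ring closure. Starting from 27, DDQ in CH2Cl2/MeOH at −40 °C should intercept the quinone methide as the benzylic methyl ether F1. After removal of the hydroquinone, catalytic CF3CO2H in CH2Cl2 at 0 °C should ionise F1, and the ring A phenol should close the ring under equilibrating conditions with no oxidant present, returning to the route at 29.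

**Step 6.** The hydrogenation may stall or lose enantioselectivity. The alkene carries a 2,6-dioxygenated aryl group that shields it and whose ether oxygens can bind iridium, and isomerisation of the alkene by the acidic hydride before reduction would erode the selectivity. The fallback gives up induction for separation. Starting from 10, hydrogenation with achiral [Ir(cod)(PCy3)(py)]PF6 should give the racemic triarylethane, and preparative chromatography on a chiral stationary phase should separate 11 from its enantiomer, the (1R)-triarylethane F2. The route is rejoined at 11.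

**Step 8.** The product's C2'–H is a 2,4-dimethoxybenzylic ether hydrogen, so DDQ may go on to the 2,3-diarylbenzofuran and erase both inner stereocentres; alternatively, hydride abstraction from the non-phenolic methylene may be too slow. The fallback avoids any oxidant. Starting from 10, hydroboration with the antipode of monoisopinocampheylborane that places hydrogen on the required face of C3', followed by NaOH/H2O2, should give the syn-addition alcohol F3. HCl in aqueous THF should then remove acetal and MOM group, ionise the 2,4-dimethoxybenzylic alcohol and let the B6 phenol close the trans ring, returning to the route at 13.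

**Step 16.** The risk is the same as in step 6 but on the most valuable alkene of the route: incomplete conversion or reduced selectivity at an alkene flanked by two large aryl groups. The fallback uses the ring A phenol instead of a metal. Starting from 23, HCl in MeOH should remove the MOM group to give the phenol alkene F4. A chiral phosphoric acid such as TRIP (its enantiomer chosen to set C3 as S) with Hantzsch ester should then protonate the alkene to the ring A ortho-quinone methide (a 2,4,6-trioxygenated benzylic cation) and deliver hydride to one face, an organocatalytic transfer hydrogenation of the kind known for ortho-hydroxy-1,1-diarylalkenes. The alkene geometry no longer matters, and the route is rejoined at 25.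

**Step 22.** HBr formed from BBr3 can protonate the electron-rich stilbene, and the resulting cation can alkylate the neighbouring resorcinol ring at C3; incomplete cleavage of eight ethers is a second risk. The fallback changes the order so that the stilbene never meets the Lewis acid. Starting from 29, BBr3 should give the octaphenol triflate F5. Suzuki–Miyaura coupling of F5 with the pinacol ester of (E)-2-(4-hydroxyphenyl)ethenylboronic acid (Pd(OAc)2, SPhos, K3PO4, aqueous THF) should then give 32 directly.

## Further compounds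

F1 | step 20 | 2-{(1S)-1-(3,5-dimethoxyphenyl)-2-[(2S,3S)-2-(2,4-dimethoxyphenyl)-3-(3,5-dimethoxyphenyl)-4-hydroxy-2,3-dihydro-1-benzofuran-7-yl]-2-methoxyethyl}-3-hydroxy-5-methoxyphenyl trifluoromethanesulfonate, both epimers at the methoxy-bearing carbon | O=S(=O)(Oc1cc(OC)cc(O)c1[C@@H](C(OC)c1ccc(O)c2c1O[C@H](c1ccc(OC)cc1OC)[C@H]2c1cc(OC)cc(OC)c1)c1cc(OC)cc(OC)c1)C(F)(F)F
F2 | step 6 | 1-(benzyloxy)-2-[(1R)-2-(2,4-dimethoxyphenyl)-1-(3,5-dimethoxyphenyl)ethyl]-4-(dimethoxymethyl)-3-(methoxymethoxy)benzene | COc1ccc(C[C@H](c2cc(OC)cc(OC)c2)c2c(OCOC)c(C(OC)OC)ccc2OCc2ccccc2)c(OC)c1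
F3 | step 8 | (1S,2S)-2-[6-(benzyloxy)-3-(dimethoxymethyl)-2-(methoxymethoxy)phenyl]-1-(2,4-dimethoxyphenyl)-2-(3,5-dimethoxyphenyl)ethan-1-ol | COc1ccc([C@@H](O)[C@@H](c2cc(OC)cc(OC)c2)c2c(OCOC)c(C(OC)OC)ccc2OCc2ccccc2)c(OC)c1
F4 | step 16 | 3-(benzyloxy)-2-{(E)-2-[(2S,3S)-4-(benzyloxy)-2-(2,4-dimethoxyphenyl)-3-(3,5-dimethoxyphenyl)-2,3-dihydro-1-benzofuran-7-yl]-1-(3,5-dimethoxyphenyl)ethenyl}-5-methoxyphenol | COc1cc(OC)cc(c1)/C(=C\c1ccc(OCc2ccccc2)c2c1O[C@H](c1ccc(OC)cc1OC)[C@H]2c1cc(OC)cc(OC)c1)c1c(O)cc(OC)cc1OCc1ccccc1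
F5 | step 22 | (2S,3S)-2-[(2S,3S)-2-(2,4-dihydroxyphenyl)-3-(3,5-dihydroxyphenyl)-4-hydroxy-2,3-dihydro-1-benzofuran-7-yl]-3-(3,5-dihydroxyphenyl)-6-hydroxy-2,3-dihydro-1-benzofuran-4-yl trifluoromethanesulfonate | O=S(=O)(Oc1cc(O)cc2c1[C@H](c1cc(O)cc(O)c1)[C@@H](c1ccc(O)c3c1O[C@H](c1ccc(O)cc1O)[C@H]3c1cc(O)cc(O)c1)O2)C(F)(F)F
A1 | alternative 1 | methyl (2S,3S)-2-{3-[(1S,2S)-2-[(tert-butyldimethylsilyl)oxy]-2-(2,4-dimethoxyphenyl)-1-(3,5-dimethoxyphenyl)ethyl]-2-hydroxy-4-[(triisopropylsilyl)oxy]phenyl}-3-(3,5-dimethoxyphenyl)-6-methoxy-2,3-dihydro-1-benzofuran-4-carboxylate | COC(=O)c1cc(OC)cc2c1[C@H](c1cc(OC)cc(OC)c1)[C@@H](c1ccc(O[Si](C(C)C)(C(C)C)C(C)C)c([C@H](c3cc(OC)cc(OC)c3)[C@H](O[Si](C)(C)C(C)(C)C)c3ccc(OC)cc3OC)c1O)O2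
A2 | alternative 2 | (2S,3S)-7-bromo-2-(2,4-dimethoxyphenyl)-3-(3,5-dimethoxyphenyl)-4-methoxy-2,3-dihydro-1-benzofuran | Brc1ccc(OC)c2c1O[C@H](c1ccc(OC)cc1OC)[C@H]2c1cc(OC)cc(OC)c1
A3 | alternative 3 | (2S,3S)-2-(2,4-dimethoxyphenyl)-3-(3,5-dimethoxyphenyl)-4-methoxy-2,3-dihydro-1-benzofuran-7-carbaldehyde | O=Cc1ccc(OC)c2c1O[C@H](c1ccc(OC)cc1OC)[C@H]2c1cc(OC)cc(OC)c1
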